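The dihydropyran ring on ring B (O1–C2–C3–C4–C4a–C8a) is cut by a retro-hetero-Diels–Alder reaction into isobutene and the ortho-quinone methide C4H2=C4a–C8a=O1. The key step exploits the phenolic O1 on C8a beside the free ring carbon C4a. A monocyclic bromocatechol aldehyde, formaldehyde and isobutene combine in one operation, which forms C4a–C4, C4–C3 and C2–O1, sets quaternary C2 and rearomatises ring B. In the precursor nothing of the heterocycle exists. Its bromine (C5) later becomes the prenyl group and its formyl group (C6) starts the propane bridge. A second quinone methide deletes the bridge carbonyl, and an aromatic Claisen rearrangement on ring A finishes.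

Key step: step 1

Numbering: ring B and its pyran ring carry chroman numbers (O1, C2, C3, C4, C4a, C5–C8, C8a). Ring A is the resorcinol ring, with C1 bearing the bridge and oxygen on C2 and C4. The target has no stereocentre.
Assumption: compounds 1 and 7 are taken as catalogue compounds.

Step 1
Reactants: 1 2-bromo-4,5-dihydroxybenzaldehyde; 2 formaldehyde (charged as paraformaldehyde); 3 isobutene
Product: 6 5-bromo-8-hydroxy-2,2-dimethylchroman-6-carbaldehyde, via Mannich base 4 (not isolated), via ortho-quinone methide 5 (not isolated)
Conditions: (CH2O)n (1.05 equiv), isobutene (15 equiv, condensed in), Bu2NH (0.2 equiv), AcOH (0.4 equiv), 1,4-dioxane, 160 °C, sealed autoclave, argon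
Reagents that add atoms: none
Why: Bu2NH and formaldehyde give an iminium ion that attacks C3 of 1 (the future C4a), ortho to the ionised 4-OH, and the Mannich base 4 loses the amine again on heating to give the ortho-quinone methide 5. In 5 the unit O1=C8a–C4a=C4H2 is a 1-oxadiene made electron-poor by the formyl and bromo groups, so it takes up isobutene in an inverse-electron-demand hetero-Diels–Alder reaction driven by the return of aromaticity to ring B. The closest known reaction type is the three-component chroman synthesis from a phenol, formaldehyde and a 1,1-disubstituted alkene under amine/acid catalysis. The six-membered O1–C2–C3–C4–C4a–C8a ring closes by an intermolecular, concerted but asynchronous [4+2] cycloaddition in which C4–C3 forms ahead of C2–O1, and no stereocentre is created. Orientation is secured by polarity, since the nucleophilic CH2 of isobutene meets the electrophilic C4 and the carbon that best carries positive charge meets O1, which gives the 2,2- and not the 3,3-dimethyl isomer. Site selectivity rests on the para-formyl group, which makes the 4-OH the acidic, ionised one and deactivates the other free carbon (C6 of 1, ortho to CHO), while a large excess of isobutene and only one equivalent of formaldehyde hold back self-condensation of 5 and a second annulation at C7.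

Step 2
Reactants: 6 5-bromo-8-hydroxy-2,2-dimethylchroman-6-carbaldehyde; 7 tributyl(3-methylbut-2-en-1-yl)stannane
Product: 8 8-hydroxy-2,2-dimethyl-5-(3-methylbut-2-enyl)chroman-6-carbaldehyde
Conditions: 7 (1.3 equiv), Pd(PPh3)4 (5 mol %), DMF, 100 °C, argon
Reagents that add atoms: none
Why: Stille cross-coupling, in which the C5–Br bond, activated by the ortho formyl group, adds to zerovalent palladium and the prenyl group passes from tin to palladium and is coupled at its less hindered CH2 end, while the neutral medium leaves the phenol and the aldehyde untouched.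

Step 3
Reactants: 9 2,4-dihydroxyacetophenone; 10 prenyl bromide (1-bromo-3-methylbut-2-ene)
Product: 11 1-[2-hydroxy-4-(3-methylbut-2-enyloxy)phenyl]ethanone
Conditions: K2CO3 (1.1 equiv), acetone, reflux
Reagents that add atoms: none
Why: Williamson ether synthesis, selective for the 4-OH because the 2-OH is held in a hydrogen bond to the acetyl oxygen and is much less nucleophilic.

Step 4
Reactants: 8 8-hydroxy-2,2-dimethyl-5-(3-methylbut-2-enyl)chroman-6-carbaldehyde; 11 1-[2-hydroxy-4-(3-methylbut-2-enyloxy)phenyl]ethanone
Product: 13 (E)-1-[2-hydroxy-4-(3-methylbut-2-enyloxy)phenyl]-3-[8-hydroxy-2,2-dimethyl-5-(3-methylbut-2-enyl)chroman-6-yl]prop-2-en-1-one, via aldol adduct 12 (not isolated)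
Conditions: KOH (50 % aq, excess), EtOH, rt, argon; then cold dilute HCl to pH 5
Reagents that add atoms: none
Why: Claisen–Schmidt condensation, in which only 11 can enolise, the C8 phenoxide of 8 is meta to the formyl group and so does not quench its electrophilicity, and E1cB loss of water from racemic 12 gives the conjugated E-enone.

Step 5
Reactants: 13 the (E)-chalcone
Product: 14 1-[2-hydroxy-4-(3-methylbut-2-enyloxy)phenyl]-3-[8-hydroxy-2,2-dimethyl-5-(3-methylbut-2-enyl)chroman-6-yl]propan-1-one
Conditions: [(PPh3)CuH]6 (5 mol %), PhMe2SiH (4 equiv), toluene, rt; then 1 M NaOH, THF; then aq NH4Cl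
Reagents that add atoms: none
Why: Copper hydride conjugate reduction, which delivers hydride only to the polarised enone carbon, so both isolated trisubstituted alkenes and the allylic aryl ether are inert, and the phenols merely consume silane and are freed again in the basic work-up.

Step 6
Reactants: 14 the dihydrochalcone
Product: 18 6-{3-[2-hydroxy-4-(3-methylbut-2-enyloxy)phenyl]propyl}-2,2-dimethyl-5-(3-methylbut-2-enyl)chroman-8-ol, via bis(ethyl carbonate) 15 (not isolated), via ring-A quinone methide 16 (not isolated), via mono(ethyl carbonate) 17 (not isolated)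
Conditions: ClCO2Et (2.4 equiv), Et3N, THF, 0 °C, filter; filtrate into NaBH4 (6 equiv), H2O–THF, 0 °C to rt; then 2 M NaOH, MeOH, rt
Reagents that add atoms: none
Why: Ortho-hydroxyl-assisted deoxygenation of an aryl ketone, in which borohydride reduces the ketone of 15, the neighbouring carbonate moves to the benzylic oxygen and leaves to give the quinone methide 16, a second hydride adds to its exocyclic carbon to give 17, and hydroxide then cleaves the remaining ring-B carbonate without touching any alkene.

Step 7
Reactants: 18 the ring-A prenyl ether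
Product: 20 kazinol D, via ortho-dienone 19 (not isolated)
Conditions: PhNEt2, 190 °C, sealed tube, argon, short heating
Reagents that add atoms: none
Why: Aromatic Claisen rearrangement, a [3,3] shift with allyl inversion that places the 1,1-dimethylallyl group on C5 of ring A (para to the donor 2-OH and unhindered) rather than on C3 (wedged between two oxygens), after which racemic 19 tautomerises to the phenol and the basic solvent suppresses acid-induced ring closure onto the vinyl group.

Compound list
1 | 2-bromo-4,5-dihydroxybenzaldehyde | O=Cc1cc(O)c(O)cc1Br | starting material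
2 | formaldehyde (as paraformaldehyde) | C=O | starting material
3 | isobutene | CC(C)=C | starting material
4 | 2-bromo-3-[(dibutylamino)methyl]-4,5-dihydroxybenzaldehyde | CCCCN(CCCC)Cc1c(O)c(O)cc(C=O)c1Br | intermediate
5 | 2-bromo-5-hydroxy-3-methylidene-4-oxocyclohexa-1,5-diene-1-carbaldehyde | C=C1C(Br)=C(C=O)C=C(O)C1=O | intermediate
6 | 5-bromo-8-hydroxy-2,2-dimethylchroman-6-carbaldehyde | CC1(C)CCc2c(Br)c(C=O)cc(O)c2O1 | intermediate
7 | tributyl(3-methylbut-2-en-1-yl)stannane | CCCC[Sn](CCCC)(CCCC)CC=C(C)C | starting material
8 | 8-hydroxy-2,2-dimethyl-5-(3-methylbut-2-enyl)chroman-6-carbaldehyde | CC(C)=CCc1c(C=O)cc(O)c2OC(C)(C)CCc12 | intermediate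
9 | 2,4-dihydroxyacetophenone | CC(=O)c1ccc(O)cc1O | starting material
10 | prenyl bromide | CC(C)=CCBr | starting material
11 | 1-[2-hydroxy-4-(3-methylbut-2-enyloxy)phenyl]ethanone | CC(=O)c1ccc(OCC=C(C)C)cc1O | intermediate
12 | racemic aldol adduct, 3-hydroxy-1-(ring A)-3-(ring B)propan-1-one | O=C(CC(O)c1cc(O)c2OC(C)(C)CCc2c1CC=C(C)C)c1ccc(OCC=C(C)C)cc1O | intermediate
13 | (E)-chalcone | O=C(/C=C/c1cc(O)c2OC(C)(C)CCc2c1CC=C(C)C)c1ccc(OCC=C(C)C)cc1O | intermediate
14 | dihydrochalcone | O=C(CCc1cc(O)c2OC(C)(C)CCc2c1CC=C(C)C)c1ccc(OCC=C(C)C)cc1O | intermediate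
15 | bis(ethyl carbonate) of 14 | CCOC(=O)Oc1cc(OCC=C(C)C)ccc1C(=O)CCc1cc(OC(=O)OCC)c2OC(C)(C)CCc2c1CC=C(C)C | intermediate
16 | ring-A ortho-quinone methide, ring-B carbonate retained | O=C1C=C(OCC=C(C)C)C=CC1=CCCc1cc(OC(=O)OCC)c2OC(C)(C)CCc2c1CC=C(C)C | intermediate
17 | O8-ethyl carbonate of 18 | Oc1cc(OCC=C(C)C)ccc1CCCc1cc(OC(=O)OCC)c2OC(C)(C)CCc2c1CC=C(C)C | intermediate
18 | 6-{3-[2-hydroxy-4-(3-methylbut-2-enyloxy)phenyl]propyl}-2,2-dimethyl-5-(3-methylbut-2-enyl)chroman-8-ol | Oc1cc(OCC=C(C)C)ccc1CCCc1cc(O)c2OC(C)(C)CCc2c1CC=C(C)C | intermediate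
19 | racemic ortho-dienone, 6-(2-methylbut-3-en-2-yl)-3-hydroxy-4-(bridge)cyclohexa-2,4-dien-1-one | C=CC(C)(C)C1C=C(CCCc2cc(O)c3OC(C)(C)CCc3c2CC=C(C)C)C(O)=CC1=O | intermediate
20 | kazinol D | C=CC(C)(C)c1cc(CCCc2cc(O)c3c(c2CC=C(C)C)CCC(C)(C)O3)c(O)cc1O | target

Total step count: 7. Longest linear sequence: 6 (steps 1, 2, 4, 5, 6, 7).

Steps most likely to fail

1. Step 1.
- **What may go wrong:** Aminomethylation at the crowded carbon between Br and OH may be slow, or attack may occur at the other free ring carbon. The quinone methide may self-condense, or tautomerise to a methyl-ortho-quinone, faster than the unactivated alkene captures it.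
- **Fallback, from 1 back to 6:** The more acidic 4-OH would be alkylated with 3-chloro-3-methylbut-1-yne (DBU, cat. CuCl2·2H2O, MeCN, 0 °C). This gives the aryl propargyl ether 2-bromo-5-hydroxy-4-[(2-methylbut-3-yn-2-yl)oxy]benzaldehyde F1. Heating in PhNEt2 (about 170 °C) should bring about a [3,3] shift onto the only free ortho carbon, a 1,5-hydrogen shift and an oxa-6π electrocyclisation. The product is 5-bromo-8-hydroxy-2,2-dimethyl-2H-chromene-6-carbaldehyde F2. Diimide (potassium azodicarboxylate, AcOH, MeOH) would saturate C3=C4 without touching the bromide or the aldehyde and lead back to 6. This variant gives up the cycloaddition, and the ring then closes at O1–C2.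

2. Step 7.
- **What may go wrong:** Site selectivity between C3 and C5 of ring A may be incomplete. Prolonged heating may cause further isomerisation of the new allyl group, or addition of the freed phenol to the vinyl group.
- **Fallback, from 18 back to 20:** Both phenols would be silylated (TBSCl, imidazole, DMF) to the bis(tert-butyldimethylsilyl) ether of 18 F3, whose bulky group on the ring-A O2 walls off C3. The rearrangement of this substrate should give the C5-(1,1-dimethylallyl) phenol bis-silyl ether F4. TBAF buffered with AcOH in THF would then free 20.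

3. Step 2.
- **What may go wrong:** Oxidative addition and transmetalation may be slow at the doubly ortho-substituted bromide. The allyl group may transpose to the branched isomer, or the stannane may be protonated by the free phenol.
- **Fallback, from 6 back to 8:** The smaller allyltributylstannane would be coupled first (Pd(PPh3)4, toluene, reflux) to give 5-allyl-8-hydroxy-2,2-dimethylchroman-6-carbaldehyde F5. The terminal alkene would then be turned into the prenyl group by cross-metathesis with 2-methylbut-2-ene (second-generation Grubbs catalyst, CH2Cl2, 40 °C), which gives 8.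

Further compounds
F1 | step 1 | 2-bromo-5-hydroxy-4-[(2-methylbut-3-yn-2-yl)oxy]benzaldehyde | C#CC(C)(C)Oc1cc(Br)c(C=O)cc1O
F2 | step 1 | 5-bromo-8-hydroxy-2,2-dimethyl-2H-chromene-6-carbaldehyde | CC1(C)C=Cc2c(Br)c(C=O)cc(O)c2O1
F3 | step 7 | bis(tert-butyldimethylsilyl) ether of 18 | CC(C)=CCOc1ccc(CCCc2cc(O[Si](C)(C)C(C)(C)C)c3OC(C)(C)CCc3c2CC=C(C)C)c(O[Si](C)(C)C(C)(C)C)c1
F4 | step 7 | kazinol D 2-O(ring A),8-O(ring B)-bis(tert-butyldimethylsilyl) ether | C=CC(C)(C)c1cc(CCCc2cc(O[Si](C)(C)C(C)(C)C)c3OC(C)(C)CCc3c2CC=C(C)C)c(O[Si](C)(C)C(C)(C)C)cc1O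
F5 | step 2 | 5-allyl-8-hydroxy-2,2-dimethylchroman-6-carbaldehyde | C=CCc1c(C=O)cc(O)c2OC(C)(C)CCc12
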